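**Strategy.** Everything rests on not coupling the three arenes: outer rings A and C are grown on ring B by disconnecting C1'–C2' and C2'–C3' in each. The feature exploited is that, in rings A and C, only the C2' oxygen (ortho to the C1'–ring B bond) is sulfated while C4'–OH and C6'–OH are free; C2' can therefore be supplied by carbon monoxide and emerge as the single unprotected phenol. One twofold rhodium-catalysed carbonylative [5+1] benzannulation closes both rings, sets the 2',4',6'-oxygen pattern and differentiates C2'–OH. Its precursor is perbenzylated ring B carrying at C2 and C4 two (Z)-2-benzyloxy-3-pivaloyloxypent-1-en-4-ynyl arms, made from a dialdehyde.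

Key step: step 10

Assumption: the target is drawn without axial descriptors and as the free bis(hydrogen sulfate), so the two hindered biaryl axes are left uncontrolled and every aryl sulfate is drawn as the free acid although it would be handled as its pyridinium or potassium salt.

Step 1
Reactants: 1 triethyl phosphonoacetate
Product: 2 triethyl diazophosphonoacetate (ethyl 2-diazo-2-(diethoxyphosphoryl)acetate)
Conditions: NaH, 4-acetamidobenzenesulfonyl azide, THF, 0 °C to rt
Reagents that add atoms: 4-acetamidobenzenesulfonyl azide, CC(=O)Nc1ccc(cc1)S(=O)(=O)N=[N+]=[N-]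
Why: Regitz diazo transfer to the doubly activated methylene of a phosphonoacetate is routine and touches neither ester type.

Step 2
Reactants: 2 triethyl diazophosphonoacetate; 3 benzyl alcohol
Product: 4 ethyl 2-(benzyloxy)-2-(diethoxyphosphoryl)acetate (racemic)
Conditions: Rh2(OAc)4 (1 mol%), BnOH (1.5 equiv), toluene, 80 °C
Reagents that add atoms: benzyl alcohol 3, OCc1ccccc1
Why: Rhodium-carbenoid O–H insertion into a primary alcohol is an established entry to α-alkoxy phosphonoacetates; the new stereocentre forms racemic and is destroyed in step 5.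

Step 3
Reactants: 5 phloroglucinol
Product: 6 2,4,6-trihydroxyisophthalaldehyde (2,4-diformylphloroglucinol)
Conditions: POCl3 (2.2 equiv), DMF, 1,4-dioxane, 0 °C to rt; then H2O
Reagents that add atoms: N,N-dimethylformamide, CN(C)C=O; water, O
Why: Vilsmeier–Haack formylation of the very electron-rich ring should stop at the dialdehyde with two equivalents of reagent because each iminium group deactivates the ring.

Step 4
Reactants: 6 2,4,6-trihydroxyisophthalaldehyde; 7 benzyl bromide
Product: 8 2,4,6-tris(benzyloxy)isophthalaldehyde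
Conditions: BnBr (3.6 equiv), K2CO3, DMF, 60 °C
Reagents that add atoms: benzyl bromide 7, BrCc1ccccc1
Why: Williamson O-benzylation, in which the two formyl groups lower the nucleophilicity of the remaining ring carbon so that O- rather than C-alkylation is expected.

Step 5
Reactants: 8 2,4,6-tris(benzyloxy)isophthalaldehyde; 4 ethyl 2-(benzyloxy)-2-(diethoxyphosphoryl)acetate
Product: 9 diethyl (2Z,2'Z)-3,3'-[2,4,6-tris(benzyloxy)-1,3-phenylene]bis[2-(benzyloxy)prop-2-enoate] (each aryl–CH cis to OBn and trans to the ester)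
Conditions: 4 (2.5 equiv), NaH, THF, 0 °C to rt
Reagents that add atoms: phosphonate 4, CCOC(=O)C(OCc1ccccc1)P(=O)(OCC)OCC
Why: Horner–Wadsworth–Emmons olefination, in which reversible addition of the stabilised α-alkoxy phosphonate anion should favour the thermodynamic Z enol ether (aryl trans to the ester), any E arm being separable here or equilibrated at the enal stage.

Step 6
Reactants: 9 diethyl (2Z,2'Z)-bis[2-(benzyloxy)prop-2-enoate]
Product: 10 (2Z,2'Z)-3,3'-[2,4,6-tris(benzyloxy)-1,3-phenylene]bis[2-(benzyloxy)prop-2-en-1-ol]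
Conditions: iBu2AlH (5 equiv), CH2Cl2, −78 to 0 °C; Rochelle salt work-up
Reagents that add atoms: none
Why: 1,2-Reduction of the enoates by the aluminium hydride gives the allylic alcohols without touching the enol-ether double bonds or the benzyl ethers, and the basic work-up protects the acid-sensitive product.

Step 7
Reactants: 10 (2Z,2'Z)-bis[2-(benzyloxy)prop-2-en-1-ol]
Product: 11 (2Z,2'Z)-3,3'-[2,4,6-tris(benzyloxy)-1,3-phenylene]bis[2-(benzyloxy)prop-2-enal]
Conditions: activated MnO2 (excess), CH2Cl2, rt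
Reagents that add atoms: none
Why: Activated MnO2 oxidises allylic alcohols under neutral heterogeneous conditions, and the push–pull enal should settle in, or be equilibrated (trace I2, daylight) to, the Z,Z geometry with each aryl trans to its formyl group.

Step 8
Reactants: 11 (2Z,2'Z)-bis[2-(benzyloxy)prop-2-enal]; 12 ethynylmagnesium bromide
Product: 13 (1Z,1'Z)-1,1'-[2,4,6-tris(benzyloxy)-1,3-phenylene]bis[2-(benzyloxy)pent-1-en-4-yn-3-ol] (mixture of carbinol diastereomers)
Conditions: HC≡CMgBr (3 equiv), THF, −78 to 0 °C; sat. aq. NH4Cl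
Reagents that add atoms: ethynylmagnesium bromide 12, C#C[Mg]Br
Why: Alkynyl Grignard reagents add 1,2 to enals; the two new carbinol stereocentres form without control, which is immaterial because each becomes the aromatic carbon C5' in step 10.

Step 9
Reactants: 13 bis(pent-1-en-4-yn-3-ol); 14 pivaloyl chloride
Product: 15 1,3,5-tris(benzyloxy)-2,4-bis[(1Z)-2-(benzyloxy)-3-(pivaloyloxy)pent-1-en-4-yn-1-yl]benzene (mixture of carbinol diastereomers)
Conditions: PivCl (3 equiv), Et3N, DMAP (cat.), CH2Cl2, 0 °C to rt; chromatography on Et3N-deactivated silica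
Reagents that add atoms: pivaloyl chloride 14, CC(C)(C)C(Cl)=O
Why: DMAP-catalysed acylation of a secondary alcohol under basic conditions avoids ionisation of the doubly activated (propargylic and vinylogous benzylic) carbinol and leaves its configuration unchanged.

Step 10
Reactants: 15 bis(3-pivaloyloxy-1,4-enyne); 16 carbon monoxide
Product: 17 1,3,5-tris(benzyloxy)-2,4-bis[2-hydroxy-4-(pivaloyloxy)-6-(benzyloxy)phenyl]benzene
Conditions: [RhCl(CO)2]2 (10 mol%), CO (10 atm), ClCH2CH2Cl, 80 °C
Reagents that add atoms: carbon monoxide 16, [C-]#[O+]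
Why: Monovalent rhodium binds each terminal alkyne and the pivalate carbonyl attacks the internal alkyne carbon, so that a 1,2-acyloxy shift through a dioxolenium intermediate gives a rhodium dienylcarbene, Rh=CH–C(OPiv)=CH–C(OBn)=CH–Ar. The carbene closes onto the enol-ether terminus to a rhodacyclohexadiene, CO inserts and C–C reductive elimination (equivalently, ketene formation and 6π-electrocyclisation) gives a cyclohexa-2,4-dienone that enolises to the phenol, the former CO carbon becoming C2'–OH between C1' and C3'. The closest known reaction type is the [RhCl(CO)2]2-catalysed carbonylative [5+1] cycloaddition of 3-acyloxy-1,4-enynes to resorcinol monoesters, of which an enol-ether alkene and a twofold run are untested extensions. Rings A and C each close as a six-membered carbocycle in a formal [5+1] mode, five carbons from the arm and one from CO. No stereocentre survives, since the carbinol centres and the transient sp3 C1' are aromatised and the two biaryl axes are not controlled. The step needs 1,2- over 1,3-acyloxy migration, which the terminal alkyne and secondary pivalate favour, and the aryl group outside the closing loop, which the Z enol ether secures, while the bulky pivaloyl group should resist transfer to the new phenol and so keep C2'–OH as the only free hydroxyl.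

Step 11
Reactants: 17 bis(2-hydroxy-4-pivaloyloxy-6-benzyloxyphenyl) terphenyl
Product: 19 1,3,5-tris(benzyloxy)-2,4-bis[6-(benzyloxy)-4-hydroxy-2-(sulfooxy)phenyl]benzene (dipotassium salt in practice), via bis(hydrogen sulfate) dipivalate 18 (not isolated)
Conditions: SO3·pyridine (8 equiv), pyridine, 50 °C; concentrate; then K2CO3, MeOH, rt; work-up at pH 8
Reagents that add atoms: sulfur trioxide pyridine complex, O=S(=O)([O-])[n+]1ccccc1
Why: O-Sulfation of the only free phenols with SO3·pyridine, followed by methanolysis of the aryl pivalates; aryl sulfate monoester anions are inert to carbonate and methoxide, so the same base forms the potassium salt and frees C4'–OH.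

Step 12
Reactants: 19 bis(sulfate) pentabenzyl ether
Product: 20 2',4,4',4'',6,6',6''-heptahydroxy-[1,1':3',1''-terphenyl]-2,2''-diyl bis(hydrogen sulfate) (CNP0320583.0; isolated as the dipotassium salt)
Conditions: H2 (1 atm), 10% Pd/C, MeOH–H2O, rt
Reagents that add atoms: none
Why: Catalytic hydrogenolysis removes all five benzyl ethers under neutral conditions that aryl sulfate salts tolerate, and no stereocentre is involved.

**Compound list**

1 | triethyl phosphonoacetate | CCOC(=O)CP(=O)(OCC)OCC | starting material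
2 | triethyl diazophosphonoacetate | CCOC(=O)C(=[N+]=[N-])P(=O)(OCC)OCC | intermediate
3 | benzyl alcohol | OCc1ccccc1 | starting material
4 | ethyl 2-(benzyloxy)-2-(diethoxyphosphoryl)acetate (racemic) | CCOC(=O)C(OCc1ccccc1)P(=O)(OCC)OCC | intermediate
5 | phloroglucinol | Oc1cc(O)cc(O)c1 | starting material
6 | 2,4,6-trihydroxyisophthalaldehyde | O=Cc1c(O)cc(O)c(C=O)c1O | intermediate
7 | benzyl bromide | BrCc1ccccc1 | starting material
8 | 2,4,6-tris(benzyloxy)isophthalaldehyde | O=Cc1c(OCc2ccccc2)cc(OCc2ccccc2)c(C=O)c1OCc1ccccc1 | intermediate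
9 | diethyl (2Z,2'Z)-3,3'-[2,4,6-tris(benzyloxy)-1,3-phenylene]bis[2-(benzyloxy)prop-2-enoate] | CCOC(=O)/C(OCc1ccccc1)=C/c1c(OCc2ccccc2)cc(OCc2ccccc2)c(/C=C(\OCc2ccccc2)C(=O)OCC)c1OCc1ccccc1 | intermediate
10 | (2Z,2'Z)-3,3'-[2,4,6-tris(benzyloxy)-1,3-phenylene]bis[2-(benzyloxy)prop-2-en-1-ol] | OC/C(OCc1ccccc1)=C/c1c(OCc2ccccc2)cc(OCc2ccccc2)c(/C=C(\OCc2ccccc2)CO)c1OCc1ccccc1 | intermediate
11 | (2Z,2'Z)-3,3'-[2,4,6-tris(benzyloxy)-1,3-phenylene]bis[2-(benzyloxy)prop-2-enal] | O=C/C(OCc1ccccc1)=C/c1c(OCc2ccccc2)cc(OCc2ccccc2)c(/C=C(\OCc2ccccc2)C=O)c1OCc1ccccc1 | intermediate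
12 | ethynylmagnesium bromide | C#C[Mg]Br | starting material
13 | (1Z,1'Z)-1,1'-[2,4,6-tris(benzyloxy)-1,3-phenylene]bis[2-(benzyloxy)pent-1-en-4-yn-3-ol] (carbinol diastereomers) | C#CC(O)/C(OCc1ccccc1)=C/c1c(OCc2ccccc2)cc(OCc2ccccc2)c(/C=C(\OCc2ccccc2)C(O)C#C)c1OCc1ccccc1 | intermediate
14 | pivaloyl chloride | CC(C)(C)C(Cl)=O | starting material
15 | 1,3,5-tris(benzyloxy)-2,4-bis[(1Z)-2-(benzyloxy)-3-(pivaloyloxy)pent-1-en-4-yn-1-yl]benzene (carbinol diastereomers) | C#CC(OC(=O)C(C)(C)C)/C(OCc1ccccc1)=C/c1c(OCc2ccccc2)cc(OCc2ccccc2)c(/C=C(\OCc2ccccc2)C(OC(=O)C(C)(C)C)C#C)c1OCc1ccccc1 | intermediate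
16 | carbon monoxide | [C-]#[O+] | starting material
17 | 1,3,5-tris(benzyloxy)-2,4-bis[2-hydroxy-4-(pivaloyloxy)-6-(benzyloxy)phenyl]benzene | Oc1cc(OC(=O)C(C)(C)C)cc(OCc2ccccc2)c1-c1c(OCc2ccccc2)cc(OCc2ccccc2)c(-c2c(O)cc(OC(=O)C(C)(C)C)cc2OCc2ccccc2)c1OCc1ccccc1 | intermediate
18 | 1,3,5-tris(benzyloxy)-2,4-bis[6-(benzyloxy)-4-(pivaloyloxy)-2-(sulfooxy)phenyl]benzene (pyridinium salt in the flask) | O=S(=O)(O)Oc1cc(OC(=O)C(C)(C)C)cc(OCc2ccccc2)c1-c1c(OCc2ccccc2)cc(OCc2ccccc2)c(-c2c(OS(=O)(=O)O)cc(OC(=O)C(C)(C)C)cc2OCc2ccccc2)c1OCc1ccccc1 | intermediate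
19 | 1,3,5-tris(benzyloxy)-2,4-bis[6-(benzyloxy)-4-hydroxy-2-(sulfooxy)phenyl]benzene (dipotassium salt in practice) | O=S(=O)(O)Oc1cc(O)cc(OCc2ccccc2)c1-c1c(OCc2ccccc2)cc(OCc2ccccc2)c(-c2c(OS(=O)(=O)O)cc(O)cc2OCc2ccccc2)c1OCc1ccccc1 | intermediate
20 | 2',4,4',4'',6,6',6''-heptahydroxy-[1,1':3',1''-terphenyl]-2,2''-diyl bis(hydrogen sulfate) | O=S(=O)(O)Oc1cc(O)cc(O)c1-c1c(O)cc(O)c(-c2c(O)cc(O)cc2OS(=O)(=O)O)c1O | target

**Step count.** Total: 12 steps. Longest linear sequence: 10 steps (steps 3–12 from phloroglucinol; the branch from triethyl phosphonoacetate, steps 1, 2 and 5–12, is equally long).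

**Steps most likely to fail**

1. Step 10. The rhodium carbene may be diverted by a 1,3-acyloxy shift to an allenyl ester or by ionisation of the doubly activated pivalate. The second annulation may also stall, because the remaining arm is shielded by the newly formed tetra-ortho-substituted biaryl. The fallback sets out from 5 and 7 and comes back at 20; it assembles the terphenyl by a twofold Suzuki–Miyaura coupling instead.
   - Central ring: exhaustive O-benzylation of 5 with 7 (K2CO3, DMF, C-benzylated by-products removed) would give 1,3,5-tris(benzyloxy)benzene F1. NBS (2 equiv, CH2Cl2, 0 °C) would give 2,4-dibromo-1,3,5-tris(benzyloxy)benzene F2.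
   - Outer ring: 3,5-bis(benzyloxy)phenol F3 (from 5 with two equivalents of 7) would be converted with MOMCl and iPr2NEt to 1,3-bis(benzyloxy)-5-(methoxymethoxy)benzene F4. Lithiation between OMOM and OBn (n-BuLi, TMEDA, THF, −78 to 0 °C) would give [2,4-bis(benzyloxy)-6-(methoxymethoxy)phenyl]lithium F5. Trapping with 2-isopropoxy-4,4,5,5-tetramethyl-1,3,2-dioxaborolane would give the pinacol boronate 2-[2,4-bis(benzyloxy)-6-(methoxymethoxy)phenyl]-4,4,5,5-tetramethyl-1,3,2-dioxaborolane F6.
   - Coupling and endgame: F2 and F6 (Pd(OAc)2, SPhos, K3PO4, toluene–H2O, 100 °C) would give 1,3,5-tris(benzyloxy)-2,4-bis[2,4-bis(benzyloxy)-6-(methoxymethoxy)phenyl]benzene F7. HCl in MeOH would free the two C2' phenols to give 1,3,5-tris(benzyloxy)-2,4-bis[2,4-bis(benzyloxy)-6-hydroxyphenyl]benzene F8. SO3·pyridine would convert these to 1,3,5-tris(benzyloxy)-2,4-bis[2,4-bis(benzyloxy)-6-(sulfooxy)phenyl]benzene F9, and hydrogenolysis of the seven benzyl ethers (H2, Pd/C) would give 20.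

2. Step 5. The twofold olefination may be sluggish at the two di-ortho-benzyloxy formyl groups and may give poor E/Z control. The fallback sets out from 8 and comes back at 9. The lithium enolate of commercial ethyl 2-(benzyloxy)acetate (LDA, THF, −78 °C) would add to both formyl groups to give diethyl 3,3'-[2,4,6-tris(benzyloxy)-1,3-phenylene]bis[2-(benzyloxy)-3-hydroxypropanoate] F10 as a diastereomer mixture. MsCl and Et3N would convert it in the flask to the bis(methanesulfonate) F11. DBU would then effect E1cB elimination to the thermodynamic Z,Z diester 9.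

3. Step 11. Sulfation may remain incomplete at the hindered C2' hydroxyls, and sulfate may be lost during work-up and chromatography of the polar salt. The fallback sets out from 17 and comes back at 18; it installs the sulfates in protected, neutral form. 2,2,2-Trichloroethyl chlorosulfate with Et3N and DMAP in THF would give the bis(2,2,2-trichloroethyl sulfate) diester of 17, F12, which can be purified on silica. Zinc dust with ammonium formate in MeOH would unmask both sulfate monoesters by reductive β-elimination, giving 18 as its ammonium salt. Compound 18 then re-enters the route at the methanolysis half of step 11.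

**Further compounds**

F1 | step 10 | 1,3,5-tris(benzyloxy)benzene | c1ccc(COc2cc(OCc3ccccc3)cc(OCc3ccccc3)c2)cc1
F2 | step 10 | 2,4-dibromo-1,3,5-tris(benzyloxy)benzene | Brc1c(OCc2ccccc2)cc(OCc2ccccc2)c(Br)c1OCc1ccccc1
F3 | step 10 | 3,5-bis(benzyloxy)phenol | Oc1cc(OCc2ccccc2)cc(OCc2ccccc2)c1
F4 | step 10 | 1,3-bis(benzyloxy)-5-(methoxymethoxy)benzene | COCOc1cc(OCc2ccccc2)cc(OCc2ccccc2)c1
F5 | step 10 | [2,4-bis(benzyloxy)-6-(methoxymethoxy)phenyl]lithium | [Li]c1c(OCOC)cc(OCc2ccccc2)cc1OCc1ccccc1
F6 | step 10 | 2-[2,4-bis(benzyloxy)-6-(methoxymethoxy)phenyl]-4,4,5,5-tetramethyl-1,3,2-dioxaborolane | COCOc1cc(OCc2ccccc2)cc(OCc2ccccc2)c1B1OC(C)(C)C(C)(C)O1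
F7 | step 10 | 1,3,5-tris(benzyloxy)-2,4-bis[2,4-bis(benzyloxy)-6-(methoxymethoxy)phenyl]benzene | COCOc1cc(OCc2ccccc2)cc(OCc2ccccc2)c1-c1c(OCc2ccccc2)cc(OCc2ccccc2)c(-c2c(OCOC)cc(OCc3ccccc3)cc2OCc2ccccc2)c1OCc1ccccc1
F8 | step 10 | 1,3,5-tris(benzyloxy)-2,4-bis[2,4-bis(benzyloxy)-6-hydroxyphenyl]benzene | Oc1cc(OCc2ccccc2)cc(OCc2ccccc2)c1-c1c(OCc2ccccc2)cc(OCc2ccccc2)c(-c2c(O)cc(OCc3ccccc3)cc2OCc2ccccc2)c1OCc1ccccc1
F9 | step 10 | 1,3,5-tris(benzyloxy)-2,4-bis[2,4-bis(benzyloxy)-6-(sulfooxy)phenyl]benzene | O=S(=O)(O)Oc1cc(OCc2ccccc2)cc(OCc2ccccc2)c1-c1c(OCc2ccccc2)cc(OCc2ccccc2)c(-c2c(OS(=O)(=O)O)cc(OCc3ccccc3)cc2OCc2ccccc2)c1OCc1ccccc1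
F10 | step 5 | diethyl 3,3'-[2,4,6-tris(benzyloxy)-1,3-phenylene]bis[2-(benzyloxy)-3-hydroxypropanoate] (diastereomer mixture) | CCOC(=O)C(OCc1ccccc1)C(O)c1c(OCc2ccccc2)cc(OCc2ccccc2)c(C(O)C(OCc2ccccc2)C(=O)OCC)c1OCc1ccccc1
F11 | step 5 | diethyl 3,3'-[2,4,6-tris(benzyloxy)-1,3-phenylene]bis[2-(benzyloxy)-3-(methylsulfonyloxy)propanoate] (diastereomer mixture) | CCOC(=O)C(OCc1ccccc1)C(OS(C)(=O)=O)c1c(OCc2ccccc2)cc(OCc2ccccc2)c(C(OS(C)(=O)=O)C(OCc2ccccc2)C(=O)OCC)c1OCc1ccccc1
F12 | step 11 | 1,3,5-tris(benzyloxy)-2,4-bis[6-(benzyloxy)-4-(pivaloyloxy)-2-[(2,2,2-trichloroethoxy)sulfonyloxy]phenyl]benzene | ClC(Cl)(Cl)COS(=O)(=O)Oc1cc(OC(=O)C(C)(C)C)cc(OCc2ccccc2)c1-c1c(OCc2ccccc2)cc(OCc2ccccc2)c(-c2c(OS(=O)(=O)OCC(Cl)(Cl)Cl)cc(OC(=O)C(C)(C)C)cc2OCc2ccccc2)c1OCc1ccccc1
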